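**Strategy.** Ring A, the 2-butanoyl-4,4-dimethylcyclohexane-1,3,5-trione ring, is not made from an aromatic ring but assembled by a Danheiser-type annulation. A 3-ethoxy-4,4-dimethylcyclobutenone (carrying CMe2, its two neighbouring oxygenated carbons and the future butanoyl-bearing CH) takes up a siloxyalkyne (the oxygenated carbon between the two C-substituted ring carbons, the bridge-bearing carbon and the bridging CH2 as a Me2N handle). One operation forms the ring bonds on both sides of the alkyne unit: butanoyl-bearing C to C–O, and CH2-bearing C to the C–O next to CMe2. The quaternary CMe2 carbon blocks aromatisation, so the 1,3,5-trioxygenated dienone results directly. Acylation and two Mannich-base couplings with rings B and C finish the trimer.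

Key step: step 3

Remark: the enolised triketone and acylphloroglucinol rings are each drawn as one tautomer; the target has no stereocentre, and the only stereocentre in the route is in the transient racemic intermediate 10.

**Step 1**
Reactants: 1 2-methylpropanoyl chloride; 2 ethoxyethyne
Product: 4 3-ethoxy-4,4-dimethylcyclobut-2-en-1-one, via dimethylketene 3 (not isolated)
Conditions: Et3N, Et2O, 0 °C to rt
Reagents that add atoms: none
Why: Et3N dehydrochlorinates 1 to dimethylketene 3, which is trapped in a regioselective ketene–ynol ether [2+2] cycloaddition (the oxygen-free alkyne carbon bonds to the ketene carbonyl carbon), the established route to 3-ethoxycyclobutenones.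

**Step 2**
Reactants: 5 ethyl N,N-dimethylglycinate
Product: 8 N,N-dimethyl-3-[(triisopropylsilyl)oxy]prop-2-yn-1-amine, via dibromoketone enolate 6 (not isolated), via lithium ynolate 7 (not isolated)
Conditions: CH2Br2, lithium 2,2,6,6-tetramethylpiperidide (2.2 equiv), THF, −78 °C; n-BuLi, −78 to 0 °C; iPr3SiCl, −78 °C to rt
Reagents that add atoms: dibromomethane BrCBr; chlorotriisopropylsilane CC(C)[Si](Cl)(C(C)C)C(C)C
Why: Kowalski ester homologation, in which LiCHBr2 adds to the ester, the dibromoketone enolate 6 undergoes Br–Li exchange and 1,2-shift to ynolate 7, and the bulky silyl chloride traps 7 on oxygen to give the siloxyalkyne.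

**Step 3**
Reactants: 4 3-ethoxy-4,4-dimethylcyclobut-2-en-1-one; 8 N,N-dimethyl-3-[(triisopropylsilyl)oxy]prop-2-yn-1-amine (1.3 equiv)
Product: 12 2-[(dimethylamino)methyl]-5-ethoxy-6,6-dimethyl-3-[(triisopropylsilyl)oxy]cyclohexa-2,4-dien-1-one, via vinylketene 9 (not isolated), via vinylcyclobutenone 10 (not isolated), via dienylketene 11 (not isolated)
Conditions: toluene, 110 °C, sealed tube, argon
Reagents that add atoms: none
Why: Heating opens 4 by 4π-electrocyclic cleavage of its C(=O)–CMe2 bond to vinylketene 9, whose ketene C=C adds across the siloxyalkyne in a [2+2] cycloaddition to give 10; a second, reversible 4π opening gives dienylketene 11, and 6π-electrocyclisation of the ketene carbon onto the CMe2 terminus closes ring A. The closest known reaction is the Danheiser benzannulation of cyclobutenones with siloxyalkynes, here stopped at the cyclohexa-2,4-dienone because the quaternary carbon cannot tautomerise, as in the thermal closure of dienylketenes to 6,6-disubstituted cyclohexadienones. The six-membered ring closes by a thermal disrotatory 6π electrocyclisation (the transient four-membered ring by [2+2]); in net terms the alkyne is inserted into the C(=O)–CH bond of 4, so the two new ring bonds are C(=O)–C(CH2NMe2) and C(OSi)–CH. No stereocentre remains, since 10 is a transient racemate. The step needs the head-to-tail regiochemistry of the [2+2], secured by the polarisation of the ynol ether (the carbon remote from oxygen attacks the ketene carbonyl carbon), and C- over N-capture of the ketene, secured by the reversibility of amine addition; the alkyne is used in excess to outrun ketene dimerisation.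

**Step 4**
Reactants: 12 2-[(dimethylamino)methyl]-5-ethoxy-6,6-dimethyl-3-[(triisopropylsilyl)oxy]cyclohexa-2,4-dien-1-one
Product: 13 2-[(dimethylamino)methyl]-3,5-dihydroxy-6,6-dimethylcyclohexa-2,4-dien-1-one
Conditions: 1 M aq. HCl, THF, 0 °C to rt; brought to pH 6 on work-up, kept cold and used at once
Reagents that add atoms: water O
Why: Acid-catalysed hydrolysis of the silyl enol ether and of the vinylogous ethyl ester (addition–elimination of water), with the amine protonated throughout so that loss of dimethylamine is held back.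

**Step 5**
Reactants: 13 2-[(dimethylamino)methyl]-3,5-dihydroxy-6,6-dimethylcyclohexa-2,4-dien-1-one
Product: 14 2-butanoyl-4-[(dimethylamino)methyl]-3,5-dihydroxy-6,6-dimethylcyclohexa-2,4-dien-1-one
Conditions: butanoic acid, DCC, DMAP, CH2Cl2–DMF, 0 °C to rt
Reagents that add atoms: butanoic acid CCCC(=O)O
Why: Steglich-type C-acylation of a cyclic triketone, in which the DCC-activated acid O-acylates the enolate and DMAP shuttles the acyl group to the only unsubstituted ring carbon (O→C acyl migration), while the amine sits protonated in the inner salt.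

**Step 6**
Reactants: 15 benzene-1,3,5-triol (phloroglucinol)
Product: 16 1-(2,4,6-trihydroxyphenyl)butan-1-one
Conditions: butanoyl chloride, AlCl3, nitrobenzene–CH2Cl2, 0 to 50 °C; aq. HCl work-up
Reagents that add atoms: butanoyl chloride CCCC(Cl)=O
Why: Friedel–Crafts acylation of the symmetrical triol; the first acyl group deactivates the ring, so monoacylation should result.

**Step 7**
Reactants: 17 2-methylbenzene-1,3,5-triol
Product: 18 1-(2,4,6-trihydroxy-3-methylphenyl)butan-1-one
Conditions: butanoyl chloride, AlCl3, nitrobenzene–CH2Cl2, 0 to 50 °C; aq. HCl work-up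
Reagents that add atoms: butanoyl chloride CCCC(Cl)=O
Why: Friedel–Crafts acylation; the two free ring positions of 17 are equivalent, so a single ketone should form.

**Step 8**
Reactants: 18 1-(2,4,6-trihydroxy-3-methylphenyl)butan-1-one
Product: 19 1-{3-[(dimethylamino)methyl]-2,4,6-trihydroxy-5-methylphenyl}butan-1-one
Conditions: N,N-dimethylmethyleneiminium iodide, Et3N (1 equiv), CH2Cl2, 0 °C to rt
Reagents that add atoms: N,N-dimethylmethyleneiminium iodide C=[N+](C)C.[I-]
Why: Mannich reaction with the preformed iminium salt at the only free ring carbon of 18.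

**Step 9**
Reactants: 19 1-{3-[(dimethylamino)methyl]-2,4,6-trihydroxy-5-methylphenyl}butan-1-one; 16 1-(2,4,6-trihydroxyphenyl)butan-1-one (3 equiv)
Product: 20 1-{3-[(3-butanoyl-2,4,6-trihydroxy-5-methylphenyl)methyl]-2,4,6-trihydroxyphenyl}butan-1-one
Conditions: 1,4-dioxane, 90 °C, N2 sweep
Reagents that add atoms: none
Why: Mannich-base alkylation, in which thermal loss of Me2NH from 19 gives an ortho-quinone methide that is captured by a free ring carbon of 16 (conjugate addition, then re-aromatisation); the two free positions of 16 are equivalent and its excess holds back double alkylation.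

**Step 10**
Reactants: 14 2-butanoyl-4-[(dimethylamino)methyl]-3,5-dihydroxy-6,6-dimethylcyclohexa-2,4-dien-1-one; 20 1-{3-[(3-butanoyl-2,4,6-trihydroxy-5-methylphenyl)methyl]-2,4,6-trihydroxyphenyl}butan-1-one
Product: 21 2-butanoyl-4-({3-butanoyl-5-[(3-butanoyl-2,4,6-trihydroxy-5-methylphenyl)methyl]-2,4,6-trihydroxyphenyl}methyl)-3,5-dihydroxy-6,6-dimethylcyclohexa-2,4-dien-1-one (CNP0086105.0)
Conditions: 1,4-dioxane, 80–90 °C, N2 sweep
Reagents that add atoms: none
Why: The same Mannich-base/quinone-methide alkylation, in which 14 loses Me2NH to the 2-methylene-trione of ring A, which is captured by the single remaining free carbon of ring B in 20.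

**Compound list**
1 | 2-methylpropanoyl chloride | CC(C)C(=O)Cl | starting material
2 | ethoxyethyne | CCOC#C | starting material
3 | dimethylketene (2-methylprop-1-en-1-one) | CC(C)=C=O | intermediate (not isolated)
4 | 3-ethoxy-4,4-dimethylcyclobut-2-en-1-one | CCOC1=CC(=O)C1(C)C | intermediate
5 | ethyl N,N-dimethylglycinate | CCOC(=O)CN(C)C | starting material
6 | lithium enolate of 1,1-dibromo-3-(dimethylamino)propan-2-one | CN(C)CC(O[Li])=C(Br)Br | intermediate (not isolated)
7 | lithium 3-(dimethylamino)prop-1-yn-1-olate | CN(C)CC#CO[Li] | intermediate (not isolated)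
8 | N,N-dimethyl-3-[(triisopropylsilyl)oxy]prop-2-yn-1-amine | CN(C)CC#CO[Si](C(C)C)(C(C)C)C(C)C | intermediate
9 | 3-ethoxy-4-methylpenta-1,3-dien-1-one (vinylketene) | CCOC(C=C=O)=C(C)C | intermediate (not isolated)
10 | 2-[(dimethylamino)methyl]-4-(1-ethoxy-2-methylprop-1-en-1-yl)-3-[(triisopropylsilyl)oxy]cyclobut-2-en-1-one (racemic) | CCOC(=C(C)C)C1C(=O)C(CN(C)C)=C1O[Si](C(C)C)(C(C)C)C(C)C | intermediate (not isolated)
11 | (3E)-2-[(dimethylamino)methyl]-5-ethoxy-6-methyl-3-[(triisopropylsilyl)oxy]hepta-1,3,5-trien-1-one (dienylketene) | O=C=C(CN(C)C)/C(O[Si](C(C)C)(C(C)C)C(C)C)=C\C(OCC)=C(C)C | intermediate (not isolated)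
12 | 2-[(dimethylamino)methyl]-5-ethoxy-6,6-dimethyl-3-[(triisopropylsilyl)oxy]cyclohexa-2,4-dien-1-one | CCOC1=CC(O[Si](C(C)C)(C(C)C)C(C)C)=C(CN(C)C)C(=O)C1(C)C | intermediate
13 | 2-[(dimethylamino)methyl]-3,5-dihydroxy-6,6-dimethylcyclohexa-2,4-dien-1-one | CN(C)CC1=C(O)C=C(O)C(C)(C)C1=O | intermediate
14 | 2-butanoyl-4-[(dimethylamino)methyl]-3,5-dihydroxy-6,6-dimethylcyclohexa-2,4-dien-1-one | CCCC(=O)C1=C(O)C(CN(C)C)=C(O)C(C)(C)C1=O | intermediate
15 | benzene-1,3,5-triol (phloroglucinol) | Oc1cc(O)cc(O)c1 | starting material
16 | 1-(2,4,6-trihydroxyphenyl)butan-1-one | CCCC(=O)c1c(O)cc(O)cc1O | intermediate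
17 | 2-methylbenzene-1,3,5-triol | Cc1c(O)cc(O)cc1O | starting material
18 | 1-(2,4,6-trihydroxy-3-methylphenyl)butan-1-one | CCCC(=O)c1c(O)cc(O)c(C)c1O | intermediate
19 | 1-{3-[(dimethylamino)methyl]-2,4,6-trihydroxy-5-methylphenyl}butan-1-one | CCCC(=O)c1c(O)c(CN(C)C)c(O)c(C)c1O | intermediate
20 | 1-{3-[(3-butanoyl-2,4,6-trihydroxy-5-methylphenyl)methyl]-2,4,6-trihydroxyphenyl}butan-1-one | CCCC(=O)c1c(O)cc(O)c(Cc2c(O)c(C)c(O)c(C(=O)CCC)c2O)c1O | intermediate
21 | 2-butanoyl-4-({3-butanoyl-5-[(3-butanoyl-2,4,6-trihydroxy-5-methylphenyl)methyl]-2,4,6-trihydroxyphenyl}methyl)-3,5-dihydroxy-6,6-dimethylcyclohexa-2,4-dien-1-one (CNP0086105.0) | CCCC(=O)C1=C(O)C(Cc2c(O)c(Cc3c(O)c(C)c(O)c(C(=O)CCC)c3O)c(O)c(C(=O)CCC)c2O)=C(O)C(C)(C)C1=O | target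

**Totals.** Total step count: 10. Longest linear sequence: 5 steps (1 or 2, then 3, 4, 5, 10).

**Steps most likely to fail**

1. Step 3. Ring opening of the gem-dimethyl cyclobutenone may be slower than thermal decay of the siloxyalkyne, and the vinylketene may dimerise or be diverted by the tertiary amine. Fallback, from 15 back to 14 by known dearomatising chemistry: phloroglucinol 15 is C-methylated twice (MeI, NaOMe, MeOH) to filicinic acid F1. Friedel–Crafts acylation (butanoyl chloride, AlCl3, nitrobenzene) then gives butyrylfilicinic acid F2. A Mannich reaction with N,N-dimethylmethyleneiminium iodide at the one free ring carbon of F2 returns to 14.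

2. Step 5. Acyl transfer to nitrogen followed by loss of the amine, self-condensation of the unmasked aminomethyl trione, or stalling at the enol ester stage may erode the C-acylation. Fallback, from 13 and 20 back to 21, with coupling before acylation: 13 is added slowly to an excess of 20 in dioxane at 80 °C to give the ring-A-unacylated trimer F3. Its only unsubstituted nucleophilic ring carbon is then acylated under Fries/Friedel–Crafts conditions (butanoyl chloride, AlCl3, nitrobenzene, 0 °C) to give 21.

3. Step 10. Exchange of methylene-bridged units by retro-Michael and re-addition, or sluggish attack at the hindered last free position of ring B, may give scrambled dimers and trimers. Fallback, from 14 back to 21, with the order of assembly reversed: 14 is heated with an excess of 16 to give the ring A–ring B dimer F4. F4 is then alkylated at its one free ring-B carbon by the ring C Mannich base 19 (dioxane, 90 °C) to give 21.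

**Further compounds**
F1 | step 3 | filicinic acid (3,5-dihydroxy-4,4-dimethylcyclohexa-2,5-dien-1-one) | CC1(C)C(O)=CC(=O)C=C1O
F2 | step 3 | butyrylfilicinic acid (2-butanoyl-3,5-dihydroxy-6,6-dimethylcyclohexa-2,4-dien-1-one) | CCCC(=O)C1=C(O)C=C(O)C(C)(C)C1=O
F3 | step 5 | 4-({3-butanoyl-5-[(3-butanoyl-2,4,6-trihydroxy-5-methylphenyl)methyl]-2,4,6-trihydroxyphenyl}methyl)-3,5-dihydroxy-6,6-dimethylcyclohexa-2,4-dien-1-one | O=C1C=C(O)C(Cc2c(O)c(Cc3c(O)c(C)c(O)c(C(=O)CCC)c3O)c(O)c(C(=O)CCC)c2O)=C(O)C1(C)C
F4 | step 10 | 2-butanoyl-4-[(3-butanoyl-2,4,6-trihydroxyphenyl)methyl]-3,5-dihydroxy-6,6-dimethylcyclohexa-2,4-dien-1-one | CCCC(=O)C1=C(O)C(Cc2c(O)cc(O)c(C(=O)CCC)c2O)=C(O)C(C)(C)C1=O
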